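**Plan**

1. Retrosynthesis: the four MOM ethers come off last. The pyranone is then contracted by taking C3 out of the ring (C3–C4 cut, C2 joined to C4), which gives a 2-aryl-2-(iodomethyl)benzofuran-3(2H)-one. This is cut at C2–CH2I (enolate alkylation), at C2–aryl (Pd α-arylation) and at O1–C2 (closure of a 2-hydroxyacetophenone).
2. Forward: ring A is bought as phloroacetophenone and C-prenylated, then the five-membered furanone is closed. Ring B is made from resorcinol (a Claisen rearrangement installs the 1,1-dimethylallyl group) and attached at C2. CH2I is added, and the furanone is enlarged to the pyranone.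
3. Enabling feature: C4 is an aryl ketone, C3 a bare CH2, and C2 carries both the ring oxygen O1 and the electron-rich B-ring aryl. A radical on an exocyclic CH2 at C2 of the benzofuranone can therefore undergo a 1,2-acyl shift to a C2 radical of the chromanone that is both benzylic and α-oxygenated.
4. Stereochemistry: the single stereocentre C2 (S) is created in the same step by face-selective hydrogen-atom transfer inside an ene-reductase. The racemic quaternary precursor converges on one planar radical.

Key step: step 10

Remark: C2 is the only stereocentre and is S (O1 > C1′ of ring B > C3 > H). Simple reagents that add atoms (prenyl bromide, MOMCl, NBS, CH2I2) are given with SMILES at the step and are not numbered. Compound 11 is drawn as the keto tautomer; its enol form is irrelevant because C2 becomes quaternary in step 9.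

**Route**

Step 1
Reactants: 1 2,4,6-trihydroxyacetophenone
Product: 2 1-[2,4,6-trihydroxy-3-(3-methylbut-2-en-1-yl)phenyl]ethan-1-one
Conditions: prenyl bromide (1.0 equiv), DBU, THF, 0 °C → rt
Reagents that add atoms: prenyl bromide (1-bromo-3-methylbut-2-ene), CC(C)=CCBr
Why: C-alkylation of the acylphloroglucinol under amidine base takes place at a ring carbon between two hydroxyls, and since the two free ring positions are equivalent, mono-prenylation can give only one regioisomer.

Step 2
Reactants: 2 1-[2,4,6-trihydroxy-3-(3-methylbut-2-en-1-yl)phenyl]ethan-1-one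
Product: 3 1-[2-hydroxy-4,6-bis(methoxymethoxy)-3-(3-methylbut-2-en-1-yl)phenyl]ethan-1-one
Conditions: MOMCl (2.2 equiv), i-Pr2NEt, CH2Cl2, 0 °C → rt
Reagents that add atoms: chloromethyl methyl ether (MOMCl), COCCl
Why: Williamson-type acetal protection should take the 4-OH and the unhindered 6-OH, while the 2-OH, hydrogen-bonded to the acetyl group and flanked by the prenyl chain, stays free and later becomes O1 next to the prenylated carbon.

Step 3
Reactants: 3 1-[2-hydroxy-4,6-bis(methoxymethoxy)-3-(3-methylbut-2-en-1-yl)phenyl]ethan-1-one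
Product: 5 4,6-bis(methoxymethoxy)-7-(3-methylbut-2-en-1-yl)-1-benzofuran-3(2H)-one, via α-iodo ketone 4 (not isolated)
Conditions: LiHMDS (2.2 equiv), THF, −78 °C; inverse addition to I2 (1.0 equiv), −78 °C; then → rt
Reagents that add atoms: none
Why: Enolate α-iodination of the phenoxide/enolate dianion followed by 5-exo-tet Williamson closure by the neighbouring phenoxide is the ω-halo-2-hydroxyacetophenone route to benzofuran-3(2H)-ones, and the low temperature with inverse addition should keep iodine away from the prenyl alkene and the free ring position.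

Step 4
Reactants: 6 resorcinol
Product: 7 3-[(3-methylbut-2-en-1-yl)oxy]phenol
Conditions: prenyl bromide (1 equiv), resorcinol (3 equiv), K2CO3, acetone, reflux
Reagents that add atoms: prenyl bromide (1-bromo-3-methylbut-2-ene), CC(C)=CCBr
Why: Williamson mono-etherification, with excess resorcinol to suppress the bis-ether.

Step 5
Reactants: 7 3-[(3-methylbut-2-en-1-yl)oxy]phenol
Product: 8 4-(2-methylbut-3-en-2-yl)benzene-1,3-diol
Conditions: PhNEt2, 190 °C, sealed tube, Ar
Reagents that add atoms: none
Why: The aromatic Claisen rearrangement ([3,3]) should deliver the inverted 1,1-dimethylallyl group to the ortho carbon para to the free hydroxyl, the less hindered site that a meta donor substituent favours.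

Step 6
Reactants: 8 4-(2-methylbut-3-en-2-yl)benzene-1,3-diol
Product: 9 2,4-bis(methoxymethoxy)-1-(2-methylbut-3-en-2-yl)benzene
Conditions: NaH, MOMCl (2.4 equiv), DMF, 0 °C → rt
Reagents that add atoms: chloromethyl methyl ether (MOMCl), COCCl
Why: Double Williamson protection with a strong base, needed because one hydroxyl is flanked by the tertiary alkyl group.

Step 7
Reactants: 9 2,4-bis(methoxymethoxy)-1-(2-methylbut-3-en-2-yl)benzene
Product: 10 1-bromo-2,4-bis(methoxymethoxy)-5-(2-methylbut-3-en-2-yl)benzene
Conditions: NBS (1.0 equiv), MeCN, 0 °C, dark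
Reagents that add atoms: N-bromosuccinimide, O=C1CCC(=O)N1Br
Why: Electrophilic aromatic bromination should go to the carbon that is ortho to one and para to the other alkoxy group (the other doubly activated carbon lies between them and is hindered), and the arene is far more nucleophilic than the monosubstituted alkene.

Step 8
Reactants: 5 4,6-bis(methoxymethoxy)-7-(3-methylbut-2-en-1-yl)-1-benzofuran-3(2H)-one; 10 1-bromo-2,4-bis(methoxymethoxy)-5-(2-methylbut-3-en-2-yl)benzene
Product: 11 rac-2-[2,4-bis(methoxymethoxy)-5-(2-methylbut-3-en-2-yl)phenyl]-4,6-bis(methoxymethoxy)-7-(3-methylbut-2-en-1-yl)-1-benzofuran-3(2H)-one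
Conditions: Pd2(dba)3 (2.5 mol%), XPhos (6 mol%), K3PO4, toluene, 80 °C, Ar; product kept under Ar
Reagents that add atoms: none
Why: Pd-catalysed ketone α-arylation (Buchwald–Hartwig type) of the acidic C2–H2 of the cyclic aryl ketone should stop after one aryl group, because the product is more acidic than 5 and rests as its hindered enolate.

Step 9
Reactants: 11 rac-2-[2,4-bis(methoxymethoxy)-5-(2-methylbut-3-en-2-yl)phenyl]-4,6-bis(methoxymethoxy)-7-(3-methylbut-2-en-1-yl)-1-benzofuran-3(2H)-one
Product: 12 rac-2-[2,4-bis(methoxymethoxy)-5-(2-methylbut-3-en-2-yl)phenyl]-2-(iodomethyl)-4,6-bis(methoxymethoxy)-7-(3-methylbut-2-en-1-yl)-1-benzofuran-3(2H)-one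
Conditions: CH2I2 (5 equiv), Cs2CO3, MeCN, 40 °C, dark, Ar
Reagents that add atoms: diiodomethane, ICI
Why: C-alkylation of the soft 2-aryl enolate with excess dihalomethane, the usual way to make Dowd–Beckwith precursors, should give the quaternary C2 bearing CH2I, whose configuration does not matter.

Step 10
Reactants: 12 rac-2-[2,4-bis(methoxymethoxy)-5-(2-methylbut-3-en-2-yl)phenyl]-2-(iodomethyl)-4,6-bis(methoxymethoxy)-7-(3-methylbut-2-en-1-yl)-1-benzofuran-3(2H)-one
Product: 13 (2S)-2-[2,4-bis(methoxymethoxy)-5-(2-methylbut-3-en-2-yl)phenyl]-5,7-bis(methoxymethoxy)-8-(3-methylbut-2-en-1-yl)-2,3-dihydro-4H-chromen-4-one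
Conditions: ene-reductase (flavin-dependent OYE family, homologue chosen from a panel, e.g. GluER-T36A), NADP+ (cat.), glucose dehydrogenase/D-glucose, KPi pH 8.0–DMSO (9:1), cyan LEDs (ca. 497 nm), 25 °C, anaerobic
Reagents that add atoms: none
Why: Proposed new method: a Dowd–Beckwith one-carbon ring expansion run inside a flavin-dependent ene-reductase; the closest known reaction types are the tin-hydride Dowd–Beckwith 1,2-acyl shift of α-(halomethyl) cyclic ketones and the photoenzymatic reductive radical cyclisations of alkyl iodides, in which flavin semiquinone ends the sequence by enantioselective hydrogen-atom transfer. Cyan-light excitation of the enzyme-templated charge-transfer complex between reduced flavin and the neopentyl C–I bond of 12 should release iodide and the primary radical on the exocyclic CH2, which adds 3-exo-trig to the C3 carbonyl carbon; the cyclopropyloxy radical then breaks the old C2–C3 bond, so the ketone carbon moves from C2 to CH2 and the five-membered furanone becomes the six-membered pyranone with that CH2 as C3. No ring is closed by an ordinary cyclisation: the new ring arises by 3-exo-trig addition followed by β-scission, a net 1,2-acyl shift that enlarges the ring by one carbon. The rearranged radical sits at C2, planar and stabilised by both O1 and the B-ring aryl, and is quenched by hydrogen-atom transfer from N5–H of the flavin semiquinone to one face; with the C4 carbonyl held in the oxyanion-binding site, C2 is the β-carbon that the enzyme reduces natively, so a homologue with the matching binding mode is chosen to give 2S, and both enantiomers of racemic 12 converge on the same radical. The step needs the acyl shift to outrun premature hydrogen transfer to the primary radical and the competing 1,2-aryl shift, which the aryl-ketone acceptor and the doubly stabilised product radical favour, and it needs the ketone not to be photoreduced (which would cleave C2–O1), which long-wavelength excitation of the charge-transfer band is meant to secure.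

Step 11
Reactants: 13 (2S)-2-[2,4-bis(methoxymethoxy)-5-(2-methylbut-3-en-2-yl)phenyl]-5,7-bis(methoxymethoxy)-8-(3-methylbut-2-en-1-yl)-2,3-dihydro-4H-chromen-4-one
Product: 14 (2S)-2-[2,4-dihydroxy-5-(2-methylbut-3-en-2-yl)phenyl]-5,7-dihydroxy-8-(3-methylbut-2-en-1-yl)-2,3-dihydro-4H-chromen-4-one (AChE-IN-17)
Conditions: 3 M aq. HCl/MeOH (1:5), 40 °C, short contact; NaHCO3 work-up
Reagents that add atoms: none
Why: Acid-catalysed acetal exchange with methanol should remove the four MOM ethers without touching C2, and temperature and time are kept low because alkenyl groups ortho to phenols can cyclise and the electron-rich 2-aryl ether can ionise under stronger acid.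

**Compound list**

1 | 2,4,6-trihydroxyacetophenone | CC(=O)c1c(O)cc(O)cc1O | starting material
2 | 1-[2,4,6-trihydroxy-3-(3-methylbut-2-en-1-yl)phenyl]ethan-1-one | CC(=O)c1c(O)cc(O)c(CC=C(C)C)c1O | intermediate
3 | 1-[2-hydroxy-4,6-bis(methoxymethoxy)-3-(3-methylbut-2-en-1-yl)phenyl]ethan-1-one | CC(=O)c1c(OCOC)cc(OCOC)c(CC=C(C)C)c1O | intermediate
4 | 1-[2-hydroxy-4,6-bis(methoxymethoxy)-3-(3-methylbut-2-en-1-yl)phenyl]-2-iodoethan-1-one (present as its lithium phenoxide) | O=C(CI)c1c(OCOC)cc(OCOC)c(CC=C(C)C)c1O | intermediate (not isolated)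
5 | 4,6-bis(methoxymethoxy)-7-(3-methylbut-2-en-1-yl)-1-benzofuran-3(2H)-one | O=C1COc2c(CC=C(C)C)c(OCOC)cc(OCOC)c12 | intermediate
6 | resorcinol (benzene-1,3-diol) | Oc1cccc(O)c1 | starting material
7 | 3-[(3-methylbut-2-en-1-yl)oxy]phenol | CC(C)=CCOc1cccc(O)c1 | intermediate
8 | 4-(2-methylbut-3-en-2-yl)benzene-1,3-diol | C=CC(C)(C)c1ccc(O)cc1O | intermediate
9 | 2,4-bis(methoxymethoxy)-1-(2-methylbut-3-en-2-yl)benzene | C=CC(C)(C)c1ccc(OCOC)cc1OCOC | intermediate
10 | 1-bromo-2,4-bis(methoxymethoxy)-5-(2-methylbut-3-en-2-yl)benzene | C=CC(C)(C)c1cc(Br)c(OCOC)cc1OCOC | intermediate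
11 | rac-2-[2,4-bis(methoxymethoxy)-5-(2-methylbut-3-en-2-yl)phenyl]-4,6-bis(methoxymethoxy)-7-(3-methylbut-2-en-1-yl)-1-benzofuran-3(2H)-one | O=C1C(c2cc(C(C)(C)C=C)c(OCOC)cc2OCOC)Oc2c(CC=C(C)C)c(OCOC)cc(OCOC)c12 | intermediate
12 | rac-2-[2,4-bis(methoxymethoxy)-5-(2-methylbut-3-en-2-yl)phenyl]-2-(iodomethyl)-4,6-bis(methoxymethoxy)-7-(3-methylbut-2-en-1-yl)-1-benzofuran-3(2H)-one | O=C1C(CI)(c2cc(C(C)(C)C=C)c(OCOC)cc2OCOC)Oc2c(CC=C(C)C)c(OCOC)cc(OCOC)c12 | intermediate
13 | (2S)-2-[2,4-bis(methoxymethoxy)-5-(2-methylbut-3-en-2-yl)phenyl]-5,7-bis(methoxymethoxy)-8-(3-methylbut-2-en-1-yl)-2,3-dihydro-4H-chromen-4-one | C=CC(C)(C)c1cc([C@@H]2CC(=O)c3c(OCOC)cc(OCOC)c(CC=C(C)C)c3O2)c(OCOC)cc1OCOC | intermediate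
14 | (2S)-2-[2,4-dihydroxy-5-(2-methylbut-3-en-2-yl)phenyl]-5,7-dihydroxy-8-(3-methylbut-2-en-1-yl)-2,3-dihydro-4H-chromen-4-one (AChE-IN-17) | C=CC(C)(C)c1cc([C@@H]2CC(=O)c3c(O)cc(O)c(CC=C(C)C)c3O2)c(O)cc1O | target

**Count and risks**

Total steps: 11. Longest linear sequence: 8 steps (steps 4 to 11, from resorcinol 6 to 14).

Steps most likely to fail:

1. Step 10 (Proposed new method). The bulky substrate may bind poorly in the active site. The primary radical may be reduced before the acyl shift. Hydrogen transfer to the C2 radical may show poor facial selectivity. The ketone may be photoreduced, with loss of the C2–O1 bond. The fallback uses known chemistry without any ring expansion; it sets out from 10 and 3 and comes back at 13. Bromine–lithium exchange on 10 (n-BuLi, THF, −78 °C) and formylation with DMF should give the benzaldehyde F1. Claisen–Schmidt condensation of F1 with 3 (KOH, EtOH) should give the 2′-hydroxychalcone F2. NaOAc in refluxing EtOH should close F2 by oxa-Michael addition through its only free phenol to the racemic flavanone F3. Kinetic resolution by Noyori-type asymmetric transfer hydrogenation (Cp*Rh–TsDPEN, HCO2H/Et3N), with the catalyst enantiomer that reduces the 2R ketone to the cis-flavan-4-ol F4, should leave 13.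

2. Step 8. Oxidative addition and C–C reductive elimination may be slow with the hindered, electron-rich bromide. Compound 5 may self-condense under base. The 2-aryl product may autoxidise at C2. The fallback sets out from 3 and 10 and comes back at 11. α-Arylation of the open-chain methyl ketone 3 as its phenoxide/enolate dianion (Pd(OAc)2, P(t-Bu)3, excess NaOt-Bu, toluene) should give the deoxybenzoin F5. Its dianion (LiHMDS, −78 °C) is iodinated at the benzylic carbon to the α-iodo deoxybenzoin F6 (not isolated), and 5-exo-tet closure by the phenoxide should give 11.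

3. Step 9. The ambident enolate may alkylate on oxygen. Substitution on CH2I2 may be slow. Two enolates may be bridged by one CH2. The fallback sets out from 11 and comes back at 12. Aldol hydroxymethylation with aqueous formaldehyde (cat. K2CO3, THF) should give the 2-(hydroxymethyl) ketone F7, and Appel-type iodination (PPh3, I2, imidazole, toluene, 60 °C) should give 12.

**Further compounds**

F1 | step 10 | 2,4-bis(methoxymethoxy)-5-(2-methylbut-3-en-2-yl)benzaldehyde | C=CC(C)(C)c1cc(C=O)c(OCOC)cc1OCOC
F2 | step 10 | (E)-1-[2-hydroxy-4,6-bis(methoxymethoxy)-3-(3-methylbut-2-en-1-yl)phenyl]-3-[2,4-bis(methoxymethoxy)-5-(2-methylbut-3-en-2-yl)phenyl]prop-2-en-1-one | O=C(/C=C/c1cc(C(C)(C)C=C)c(OCOC)cc1OCOC)c1c(OCOC)cc(OCOC)c(CC=C(C)C)c1O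
F3 | step 10 | rac-2-[2,4-bis(methoxymethoxy)-5-(2-methylbut-3-en-2-yl)phenyl]-5,7-bis(methoxymethoxy)-8-(3-methylbut-2-en-1-yl)-2,3-dihydro-4H-chromen-4-one | C=CC(C)(C)c1cc(C2CC(=O)c3c(OCOC)cc(OCOC)c(CC=C(C)C)c3O2)c(OCOC)cc1OCOC
F4 | step 10 | (2R,4R)-2-[2,4-bis(methoxymethoxy)-5-(2-methylbut-3-en-2-yl)phenyl]-5,7-bis(methoxymethoxy)-8-(3-methylbut-2-en-1-yl)-3,4-dihydro-2H-chromen-4-ol (cis) | O[C@@H]1C[C@H](c2cc(C(C)(C)C=C)c(OCOC)cc2OCOC)Oc2c(CC=C(C)C)c(OCOC)cc(OCOC)c12
F5 | step 8 | 1-[2-hydroxy-4,6-bis(methoxymethoxy)-3-(3-methylbut-2-en-1-yl)phenyl]-2-[2,4-bis(methoxymethoxy)-5-(2-methylbut-3-en-2-yl)phenyl]ethan-1-one | O=C(Cc1cc(C(C)(C)C=C)c(OCOC)cc1OCOC)c1c(OCOC)cc(OCOC)c(CC=C(C)C)c1O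
F6 | step 8 | 1-[2-hydroxy-4,6-bis(methoxymethoxy)-3-(3-methylbut-2-en-1-yl)phenyl]-2-iodo-2-[2,4-bis(methoxymethoxy)-5-(2-methylbut-3-en-2-yl)phenyl]ethan-1-one | O=C(C(I)c1cc(C(C)(C)C=C)c(OCOC)cc1OCOC)c1c(OCOC)cc(OCOC)c(CC=C(C)C)c1O
F7 | step 9 | rac-2-[2,4-bis(methoxymethoxy)-5-(2-methylbut-3-en-2-yl)phenyl]-2-(hydroxymethyl)-4,6-bis(methoxymethoxy)-7-(3-methylbut-2-en-1-yl)-1-benzofuran-3(2H)-one | O=C1C(CO)(c2cc(C(C)(C)C=C)c(OCOC)cc2OCOC)Oc2c(CC=C(C)C)c(OCOC)cc(OCOC)c12
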